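In this closed, stirred vessel the starting material reads 40.7% after 1.00 h while product reads 5.2%, and product then climbs roughly in a straight line.

| flask | starting material | reagent | free catalyst | second catalyst | remark |
|---|---|---|---|---|---|
| alpha | 17 mM | 16.2 mM | 0.17 mM | 12 µM | the very flask that is asked about, followed so far |
| flask | 17 mM | 16.2 mM | 0.17 mM | 12 µM |  |

alpha run (percent of the starting material charged)

| time / h | product / % | starting material / % |
|---|---|---|
| 1.00 | 5.2 | 40.7 |
| 2.00 | 5.2 | 38.9 |
| 3.00 | 9.4 | 37.7 |
| 4.00 | 11.3 | 35.9 |
| 5.00 | 14.8 | 34.3 |
| 6.00 | 16.8 | 35.3 |

(standard deviation of a reading: 1 percentage point)

- apparent order in free catalyst when 20% of the starting material are converted (percent change of the rate of making product for one percent more free catalyst charged)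

- "the catalyst" is free catalyst with its forms; second catalyst is a second catalyst
- no earlier run changes the charge of free catalyst; that part of a forecast is a guess

Two chemists argue over these readings. The first holds that free catalyst still has a hand in the pace of making product, and the forecast is that side's number, 0.3: “a low fractional order, with a wide range”.

The second, whose reckoning follows, sees a filling step feeding a draining step. What vanished in the first hour without appearing as product gives a filling rate of at least 9.20 mM/h, while the product readings from 1.00 h to 6.00 h give a draining rate of 0.394 mM/h. Filling over draining is the margin, read as at least 23.3, or 1.37 powers of ten. Filling is thus faster than draining, which makes draining the rate-limiting step.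

Two steps in a row each cost time inversely to their rate, so filling takes one part in one plus the margin. If free catalyst acts on filling, its order is that share, at most 0.0411. The first chemist's number needs a margin of 2.33, which is smaller than the margin read here; that view belongs to a region where filling and draining stand that close, and these readings do not place this flask there.

The flask gives −1.3 × 10⁻⁵.

    starting material + free catalyst ⇌ free catalyst + open intermediate (K = 1.40, k = 1720 /M/min)
    second catalyst + open intermediate ⇌ catalyst intermediate (K = 1120 /M, k = 22100 /M/min)
    reagent + catalyst intermediate → second catalyst + product (k = 51.2 /M/min)
    2 free catalyst ⇌ resting dimer, settled at all times (K = 4900 /M)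

At 1.50 h the catalyst intermediate holds 91.0% of the second catalyst, and the reagent enters at the step that uses it up. Draining takes the rest of the time, so the margin puts the order in reagent at 20% conversion at no less than 0.959, and the flask gives 0.99.

Readings and results are simulated with constants of no real substance, and the scatter is random.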